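The carbocycle fused to the γ-pyrone at C4a/C8a is opened at the C6–C7 bond, the centre of the C5–C8 tetraol. Both carbons are then aldehydes, each flanked by a silyloxy stereocentre (C5, C8) that sits on the pyrone ring. A trans-selective titanocene pinacol cyclisation of this 1,6-dialdehyde closes the six-membered ring and sets C6 and C7 in one operation; the peri C4 carbonyl, which forces the C5 silyloxy group pseudo-axial, decides between the two trans diols. The precursor is a 2,3,6-trisubstituted 4-pyranone with two α-silyloxyacetaldehyde arms, built from (S)-3-hydroxy-γ-butyrolactone (C5), methyl (S)-glycerate (C8) and an aryl butyne by ynone aldol, oxidation and 6-endo closure.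

Key step: step 11

Remark: the chromone numbering of the target (O1, C2–C4, C4a, C5–C8, C8a) is used for all intermediates. Methyl (S)-2,3-dihydroxypropanoate is taken as a purchased material; otherwise it is one acidic methanolysis away from the commercial methyl (S)-2,2-dimethyl-1,3-dioxolane-4-carboxylate.

Step 1
Reactants: 1 [3-(benzyloxy)-4-methoxyphenyl]methanol
Product: 2 2-(benzyloxy)-4-(bromomethyl)-1-methoxybenzene
Conditions: PBr3, Et2O, 0 °C
Reagents that add atoms: phosphorus tribromide, BrP(Br)Br
Why: Bromination of an electron-rich benzylic alcohol through its dibromophosphite (SN2 displacement by bromide) is routine and should leave both aryl ethers untouched.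

Step 2
Reactants: 2 2-(benzyloxy)-4-(bromomethyl)-1-methoxybenzene
Product: 3 2-(benzyloxy)-4-(but-3-yn-1-yl)-1-methoxybenzene
Conditions: HC≡CCH2MgBr (prepared beforehand from propargyl bromide, Mg and catalytic HgCl2), Et2O, 0 °C to rt
Reagents that add atoms: propargylmagnesium bromide, C#CC[Mg]Br
Why: The propargyl Grignard reagent, present as its allenyl form, should be alkylated by the reactive benzylic bromide at the γ-carbon (SE2′ Grignard coupling) to give the homopropargyl arene.

Step 3
Reactants: 4 (S)-4-hydroxydihydrofuran-2(3H)-one [(S)-3-hydroxy-γ-butyrolactone]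
Product: 5 (S)-3,4-dihydroxy-N-methoxy-N-methylbutanamide
Conditions: MeNH(OMe)·HCl, AlMe3, CH2Cl2, 0 °C to rt; aqueous potassium sodium tartrate
Reagents that add atoms: N,O-dimethylhydroxylamine hydrochloride, CNOC.Cl
Why: Aminolysis of the lactone by the aluminium amide made from AlMe3 and the hydroxylamine salt (Weinreb amidation) opens the ring at the acyl carbon, so the future C5 stereocenter, which is not a reacting center, is carried over unchanged from the chiral pool.

Step 4
Reactants: 5 (S)-3,4-dihydroxy-N-methoxy-N-methylbutanamide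
Product: 6 (S)-N-methoxy-N-methyl-3,4-bis(triethylsilyloxy)butanamide
Conditions: Et3SiCl, imidazole, DMF, 0 °C to rt
Reagents that add atoms: chlorotriethylsilane, CC[Si](Cl)(CC)CC
Why: Imidazole-promoted silylation of both hydroxyl groups is standard and removes the risk of relactonisation of the hydroxy amide.

Step 5
Reactants: 3 2-(benzyloxy)-4-(but-3-yn-1-yl)-1-methoxybenzene; 6 (S)-N-methoxy-N-methyl-3,4-bis(triethylsilyloxy)butanamide
Product: 8 (S)-8-[3-(benzyloxy)-4-methoxyphenyl]-1,2-bis(triethylsilyloxy)oct-5-yn-4-one, via lithium acetylide 7 (not isolated)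
Conditions: 3, n-BuLi, THF, −78 °C; then 6, −78 to 0 °C; H2O quench
Reagents that add atoms: none
Why: Addition of the lithium acetylide to the Weinreb amide should stop at the chelated tetrahedral intermediate and give the ynone on work-up (Weinreb ketone synthesis), with the β-silyloxy center untouched at low temperature.

Step 6
Reactants: 9 methyl (S)-2,3-dihydroxypropanoate
Product: 10 methyl (S)-2,3-bis(triethylsilyloxy)propanoate
Conditions: Et3SiCl, imidazole, DMF, 0 °C to rt
Reagents that add atoms: chlorotriethylsilane, CC[Si](Cl)(CC)CC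
Why: Standard bis-silylation of the glycerate diol, whose stereocenter becomes C8 of the target.

Step 7
Reactants: 10 methyl (S)-2,3-bis(triethylsilyloxy)propanoate
Product: 11 (S)-2,3-bis(triethylsilyloxy)propanal
Conditions: i-Bu2AlH, CH2Cl2, −78 °C; aqueous potassium sodium tartrate; used crude
Reagents that add atoms: none
Why: At −78 °C the α-silyloxy ester should be reduced only as far as the chelated aluminium hemiacetal, which releases the aldehyde on work-up (partial ester reduction) with the future C8 center intact.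

Step 8
Reactants: 8 (S)-8-[3-(benzyloxy)-4-methoxyphenyl]-1,2-bis(triethylsilyloxy)oct-5-yn-4-one; 11 (S)-2,3-bis(triethylsilyloxy)propanal
Product: 13 aldol adduct (2S)-8-[3-(benzyloxy)-4-methoxyphenyl]-3-[(2S)-1-hydroxy-2,3-bis(triethylsilyloxy)propyl]-1,2-bis(triethylsilyloxy)oct-5-yn-4-one as a mixture of epimers at C3 and C1′, via lithium enolate 12 (not isolated)
Conditions: LiN(SiMe3)2, THF, −78 °C; then 11, −78 °C; H2O quench
Reagents that add atoms: none
Why: The ynone has a single enolisable position (the CH2 that becomes C4a), so its lithium enolate adds to the α-silyloxy aldehyde in an aldol reaction that forms the C4a–C8a bond; the two new centers are of no consequence because both become sp2 in step 9.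

Step 9
Reactants: 13 aldol adduct
Product: 15 6-{2-[3-(benzyloxy)-4-methoxyphenyl]ethyl}-2,3-bis[(1S)-1,2-bis(triethylsilyloxy)ethyl]-4H-pyran-4-one, via diketone 14 (not isolated)
Conditions: Dess–Martin periodinane, NaHCO3, CH2Cl2, 0 °C to rt; then DMAP (0.2 equiv), MeCN, rt
Reagents that add atoms: none
Why: Dess–Martin oxidation gives the 2-acyl ynone 14, and DMAP, by adding to the ynone β-carbon (C2) and being displaced there by the enol oxygen on C8a, allows only the 6-endo oxa-Michael closure to the 4-pyranone (as in ynone-to-chromone cyclisations), while C5 and C8 are not enolised under these mild conditions.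

Step 10
Reactants: 15 pyranone with four triethylsilyl ethers
Product: 16 (2R)-2-{6-[2-(3-benzyloxy-4-methoxyphenyl)ethyl]-4-oxo-3-[(1S)-2-oxo-1-(triethylsilyloxy)ethyl]-4H-pyran-2-yl}-2-(triethylsilyloxy)acetaldehyde
Conditions: (COCl)2, DMSO, CH2Cl2, −78 to −30 °C; then i-Pr2NEt, −78 °C; cold pH 7 work-up; used at once
Reagents that add atoms: none
Why: Under Swern conditions primary triethylsilyl ethers are cleaved by the chlorosulfonium salt and oxidised in the same flask while secondary ones survive (direct Swern oxidation of primary silyl ethers), which should unveil both formyl groups (C6 and C7) in one operation; the change of the C8 descriptor from S to R is a priority effect only.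

Step 11
Reactants: 16 dialdehyde
Product: 18 2-{2-[3-(benzyloxy)-4-methoxyphenyl]ethyl}-6,7-dihydroxy-5,8-bis(triethylsilyloxy)-5,6,7,8-tetrahydro-4H-chromen-4-one with 5,6-cis, 6,7-trans, 7,8-trans configuration, via titanium diolate 17 (not isolated)
Conditions: Cp2TiCl2, i-PrMgCl, THF, −78 °C to rt; PhMgBr, −78 °C (gives Cp2TiPh, trivalent titanium, 3 equiv); slow addition of 16, −78 to −40 °C; aqueous NaHCO3, air
Reagents that add atoms: none
Why: Cp2TiPh transfers one electron to each formyl group and the two titanium-bound ketyls at C6 and C7 combine, a reductive pinacol cyclisation whose closest precedent is the trans-selective titanocene-phenyl coupling of hexanedial to trans-cyclohexane-1,2-diol. The six-membered carbocycle closes by 6-exo-trig attack of the C6 ketyl on the titanium-activated C7 carbonyl (or by collapse of the 1,6-bis-ketyl), the C4a=C8a bond of the pyranone holding the two arms cis. C6 and C7 are set relative to each other by the two bulky Cp2Ti(Ph)O groups, which should take anti, pseudo-equatorial positions in the half-chair transition state and so give the trans diol. Of the two trans diols, each of which has one new oxygen syn and one anti to its silyloxy neighbour, the one needed keeps the C5 silyloxy group pseudo-axial, away from the peri C4 carbonyl (allylic 1,3 strain), which places C6–O cis to C5–O and C7–O trans to the pseudo-equatorial C8–O; the other would push the C5 silyloxy group into the plane of the C4 carbonyl. Chemoselectivity rests on the mild reductant, which should reduce aldehydes but not the vinylogous-ester carbonyl of the pyranone or the benzyl and silyl ethers, and C5 and C8 stay intact as long as the aldehydes are not enolised.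

Step 12
Reactants: 18 trans-diol bis(triethylsilyl) ether
Product: 19 (5S,6S,7R,8S)-5,6,7,8-tetrahydroxy-2-[2-(3-hydroxy-4-methoxyphenyl)ethyl]-5,6,7,8-tetrahydro-4H-chromen-4-one
Conditions: 10% Pd/C, MeOH, rt; then H2 (1 atm), rt
Reagents that add atoms: none
Why: Palladium on carbon in methanol is known to methanolyse triethylsilyl ethers, and under hydrogen the same catalyst hydrogenolyses the aryl benzyl ether, while the electron-poor pyranone and its allylic carbinols should not be reduced under these mild conditions (global deprotection).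

Compound list
1 | [3-(benzyloxy)-4-methoxyphenyl]methanol | COc1ccc(CO)cc1OCc1ccccc1 | starting material
2 | 2-(benzyloxy)-4-(bromomethyl)-1-methoxybenzene | COc1ccc(CBr)cc1OCc1ccccc1 | intermediate
3 | 2-(benzyloxy)-4-(but-3-yn-1-yl)-1-methoxybenzene | COc1ccc(CCC#C)cc1OCc1ccccc1 | intermediate
4 | (S)-4-hydroxydihydrofuran-2(3H)-one | O=C1C[C@H](O)CO1 | starting material
5 | (S)-3,4-dihydroxy-N-methoxy-N-methylbutanamide | CON(C)C(=O)C[C@H](O)CO | intermediate
6 | (S)-N-methoxy-N-methyl-3,4-bis(triethylsilyloxy)butanamide | CON(C)C(=O)C[C@H](O[Si](CC)(CC)CC)CO[Si](CC)(CC)CC | intermediate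
7 | lithium acetylide of 3 | COc1ccc(CCC#C[Li])cc1OCc1ccccc1 | intermediate
8 | (S)-8-[3-(benzyloxy)-4-methoxyphenyl]-1,2-bis(triethylsilyloxy)oct-5-yn-4-one | COc1ccc(CCC#CC(=O)C[C@H](O[Si](CC)(CC)CC)CO[Si](CC)(CC)CC)cc1OCc1ccccc1 | intermediate
9 | methyl (S)-2,3-dihydroxypropanoate | COC(=O)[C@@H](O)CO | starting material
10 | methyl (S)-2,3-bis(triethylsilyloxy)propanoate | COC(=O)[C@@H](O[Si](CC)(CC)CC)CO[Si](CC)(CC)CC | intermediate
11 | (S)-2,3-bis(triethylsilyloxy)propanal | O=C[C@@H](O[Si](CC)(CC)CC)CO[Si](CC)(CC)CC | intermediate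
12 | lithium enolate of 8 (enolate between C3 and C4 of 8, geometry not defined) | COc1ccc(CCC#CC(O[Li])=C[C@H](O[Si](CC)(CC)CC)CO[Si](CC)(CC)CC)cc1OCc1ccccc1 | intermediate
13 | (2S)-8-[3-(benzyloxy)-4-methoxyphenyl]-3-[(2S)-1-hydroxy-2,3-bis(triethylsilyloxy)propyl]-1,2-bis(triethylsilyloxy)oct-5-yn-4-one, epimers at C3 and C1′ | COc1ccc(CCC#CC(=O)C([C@H](O[Si](CC)(CC)CC)CO[Si](CC)(CC)CC)C(O)[C@@H](O[Si](CC)(CC)CC)CO[Si](CC)(CC)CC)cc1OCc1ccccc1 | intermediate
14 | (2S)-8-[3-(benzyloxy)-4-methoxyphenyl]-3-[(2S)-2,3-bis(triethylsilyloxy)propanoyl]-1,2-bis(triethylsilyloxy)oct-5-yn-4-one (drawn as the diketo form) | COc1ccc(CCC#CC(=O)C([C@H](O[Si](CC)(CC)CC)CO[Si](CC)(CC)CC)C(=O)[C@@H](O[Si](CC)(CC)CC)CO[Si](CC)(CC)CC)cc1OCc1ccccc1 | intermediate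
15 | 6-{2-[3-(benzyloxy)-4-methoxyphenyl]ethyl}-2,3-bis[(1S)-1,2-bis(triethylsilyloxy)ethyl]-4H-pyran-4-one | COc1ccc(CCc2cc(=O)c(c(o2)[C@@H](O[Si](CC)(CC)CC)CO[Si](CC)(CC)CC)[C@H](O[Si](CC)(CC)CC)CO[Si](CC)(CC)CC)cc1OCc1ccccc1 | intermediate
16 | (2R)-2-{6-[2-(3-benzyloxy-4-methoxyphenyl)ethyl]-4-oxo-3-[(1S)-2-oxo-1-(triethylsilyloxy)ethyl]-4H-pyran-2-yl}-2-(triethylsilyloxy)acetaldehyde | COc1ccc(CCc2cc(=O)c(c(o2)[C@@H](O[Si](CC)(CC)CC)C=O)[C@H](O[Si](CC)(CC)CC)C=O)cc1OCc1ccccc1 | intermediate
17 | 6,7-bis[phenylbis(cyclopentadienyl)titanium] diolate of 18 (tetravalent titanium, cyclopentadienyl rings drawn σ-bonded) | COc1ccc(CCc2cc(=O)c3c(o2)[C@@H](O[Si](CC)(CC)CC)[C@H](O[Ti](c4ccccc4)(C4C=CC=C4)C4C=CC=C4)[C@@H](O[Ti](c4ccccc4)(C4C=CC=C4)C4C=CC=C4)[C@H]3O[Si](CC)(CC)CC)cc1OCc1ccccc1 | intermediate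
18 | 2-{2-[3-(benzyloxy)-4-methoxyphenyl]ethyl}-6,7-dihydroxy-5,8-bis(triethylsilyloxy)-5,6,7,8-tetrahydro-4H-chromen-4-one; (5S,6R,7R,8S) by the priority rules because the silyl ethers change the ranking at C6, spatially as in the target | COc1ccc(CCc2cc(=O)c3c(o2)[C@@H](O[Si](CC)(CC)CC)[C@H](O)[C@@H](O)[C@H]3O[Si](CC)(CC)CC)cc1OCc1ccccc1 | intermediate
19 | (5S,6S,7R,8S)-5,6,7,8-tetrahydroxy-2-[2-(3-hydroxy-4-methoxyphenyl)ethyl]-5,6,7,8-tetrahydro-4H-chromen-4-one | COc1ccc(CCc2cc(=O)c3c(o2)[C@@H](O)[C@H](O)[C@@H](O)[C@H]3O)cc1O | target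

Total step count: 12. Longest linear sequence: 8 steps (4 → 5 → 6 → 8 → 13 → 15 → 16 → 18 → 19; the sequence from 1 is equally long).

Steps most likely to fail

Step 11. The coupling may not discriminate well between the two trans diols or may leak to the cis diols, and the ketyls may be reduced to alcohols without coupling. The fallback sets out from 16 and comes back at 18. Coupling with SmI2 (divalent samarium, THF, t-BuOH, −78 °C) follows the well-established chelated course, in which the two new hydroxyls are cis to each other and each is anti to its silyloxy neighbour. It should therefore give the 6-epimer of 18, the cis-diol F1. In F1 the C6 hydroxyl is axial because the C5 silyloxy group is pseudo-axial. Bu2SnO (toluene, reflux) converts the diol into the dibutylstannylene acetal F2, and brominolysis (Br2, Bu3N, CH2Cl2, 0 °C) oxidises the axial C6 oxygen to give the 6-oxo-7-hydroxy ketol F3. Reduction of F3 with Me4NBH(OAc)3 (MeCN/AcOH, −20 °C) delivers hydride from the face of the C7 hydroxyl, which is also the face away from the pseudo-axial C5 silyloxy group. This should give the equatorial C6 alcohol trans to C7–OH, which is 18.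

Step 9. The enolised 1,3-diketone may lose the C5 silyloxy group by β-elimination before it cyclises, or may close to the five-membered furanone. The fallback sets out from 13 and comes back at 15, and reverses the order of events. The β-hydroxy ynone 13 is cyclised first with catalytic Ph3PAuNTf2 (or AgOTf) in CH2Cl2, a 6-endo hydroalkoxylation that gives the 2,3-dihydro-4H-pyran-4-one F4 without ever forming a diketone. Dehydrogenation across C4a–C8a with IBX in DMSO at 65 °C then gives 15.

Step 10. The oxidative desilylation may stop at one arm, may strip a secondary silyl ether, or the amine base may epimerise C5 or C8 of the α-silyloxy aldehydes. The fallback sets out from 15 and comes back at 16, and separates the two events. HF·pyridine buffered with pyridine (THF, 0 °C) removes only the two primary silyl groups to give the diol F5. Base-free oxidation with Dess–Martin periodinane and NaHCO3 in CH2Cl2 then gives 16.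

Further compounds
F1 | step 11 | 2-{2-[3-(benzyloxy)-4-methoxyphenyl]ethyl}-6,7-dihydroxy-5,8-bis(triethylsilyloxy)-5,6,7,8-tetrahydro-4H-chromen-4-one, 6-epimer of 18 (5,6-trans, 6,7-cis, 7,8-trans) | COc1ccc(CCc2cc(=O)c3c(o2)[C@@H](O[Si](CC)(CC)CC)[C@H](O)[C@H](O)[C@H]3O[Si](CC)(CC)CC)cc1OCc1ccccc1
F2 | step 11 | 6,7-O-dibutylstannylene acetal of F1 | COc1ccc(CCc2cc(=O)c3c(o2)[C@@H](O[Si](CC)(CC)CC)[C@H](O[Sn]4(CCCC)CCCC)[C@H](O4)[C@H]3O[Si](CC)(CC)CC)cc1OCc1ccccc1
F3 | step 11 | (5S,7S,8S)-2-{2-[3-(benzyloxy)-4-methoxyphenyl]ethyl}-7-hydroxy-5,8-bis(triethylsilyloxy)-7,8-dihydro-4H-chromene-4,6(5H)-dione | COc1ccc(CCc2cc(=O)c3c(o2)[C@@H](O[Si](CC)(CC)CC)[C@H](O)C(=O)[C@H]3O[Si](CC)(CC)CC)cc1OCc1ccccc1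
F4 | step 9 | 6-{2-[3-(benzyloxy)-4-methoxyphenyl]ethyl}-2,3-bis[(1S)-1,2-bis(triethylsilyloxy)ethyl]-2,3-dihydro-4H-pyran-4-one, epimers at C2 and C3 | COc1ccc(CCC2=CC(=O)C([C@H](O[Si](CC)(CC)CC)CO[Si](CC)(CC)CC)C(O2)[C@@H](O[Si](CC)(CC)CC)CO[Si](CC)(CC)CC)cc1OCc1ccccc1
F5 | step 10 | 6-{2-[3-(benzyloxy)-4-methoxyphenyl]ethyl}-2,3-bis[(1S)-2-hydroxy-1-(triethylsilyloxy)ethyl]-4H-pyran-4-one | COc1ccc(CCc2cc(=O)c(c(o2)[C@@H](O[Si](CC)(CC)CC)CO)[C@H](O[Si](CC)(CC)CC)CO)cc1OCc1ccccc1
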